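**Retrosynthetic overview**
- Last step: the cyclopentane and the eight-membered ring are closed together by a two-carbon ring expansion, in which the tetronate C=C of a tricyclic aldehyde is inserted into the C1–C2 bond of a chiral cyclohexane-1,3-dione (aldol, Michael addition, cyclobutanolate fragmentation).
- Tricyclic aldehyde (tetronate fused to a 2-oxabicyclo[2.2.2]octane): ether bridge by trans opening of an epoxide by a tetronic acid, itself from Dieckmann closure of an α-acetoxy ester.
- Functionalised cyclohexene: MeLi addition to a 2-methylcyclohexenone and ester-enolate acetoxylation; the enone from a catalytic asymmetric Diels–Alder reaction of a 2-silyloxydiene with methyl (E)-4-oxobut-2-enoate.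
- Dione: Michael/Claisen annulation of the pivaldehyde acetal of (R)-lactic acid with 3-methylbut-3-en-2-one.
- Ring order: cyclohexene, then tetronic acid (butenolide), then oxa-bridge; the six-membered dione separately; cyclopentane and cyclooctane in one final operation.

Assumption: the Z-enol in the target SMILES is taken as the hydrogen-bonded tautomer of the β-keto lactone, and all three starting materials are taken as catalogue compounds.

**Step 1**
Reactants: 1 3-methylbut-3-en-2-one
Product: 2 3-methyl-2-[(triisopropylsilyl)oxy]buta-1,3-diene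
Conditions: i-Pr3SiOTf, Et3N, CH2Cl2, 0 °C
Reagents that add atoms: triisopropylsilyl triflate, CC(C)[Si](C(C)C)(C(C)C)OS(=O)(=O)C(F)(F)F
Why: Soft enolisation and O-silylation of the methyl ketone (silyl enol ether formation) gives the 2-silyloxydiene; no stereocentre is formed.

**Step 2**
Reactants: 2 3-methyl-2-[(triisopropylsilyl)oxy]buta-1,3-diene; 3 methyl (E)-4-oxobut-2-enoate
Product: 4 methyl (1S,6S)-6-formyl-4-methyl-3-[(triisopropylsilyl)oxy]cyclohex-3-ene-1-carboxylate
Conditions: 3,3-diphenyl-1-(o-tolyl)tetrahydro-1H,3H-pyrrolo[1,2-c][1,3,2]oxazaborole·HNTf2 (20 mol %; the antipode that gives the 1S,6S adduct), CH2Cl2, −78 °C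
Reagents that add atoms: none
Why: Catalytic enantioselective Diels–Alder reaction in which the cationic oxazaborolidine binds the formyl group, so the diene CH2 next to C–OSi bonds to the carbon β to CHO (para orientation), the E-dienophile fixes CHO and CO2Me trans, and face shielding by the catalyst (attack on the Si face of the formyl-bearing carbon) sets both stereocentres.

**Step 3**
Reactants: 4 methyl (1S,6S)-6-formyl-4-methyl-3-[(triisopropylsilyl)oxy]cyclohex-3-ene-1-carboxylate
Product: 5 methyl (1S,6S)-6-(dimethoxymethyl)-4-methyl-3-[(triisopropylsilyl)oxy]cyclohex-3-ene-1-carboxylate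
Conditions: HC(OMe)3, MeOH, pyridinium p-toluenesulfonate (5 mol %), 0 °C
Reagents that add atoms: trimethyl orthoformate, COC(OC)OC; methanol, CO
Why: Chemoselective acetalisation of the aldehyde (the hindered triisopropylsilyl enol ether and the ester survive) masks it before the basic steps and before the γ-formyl enone can form; no stereocentre changes.

**Step 4**
Reactants: 5 methyl (1S,6S)-6-(dimethoxymethyl)-4-methyl-3-[(triisopropylsilyl)oxy]cyclohex-3-ene-1-carboxylate
Product: 6 methyl (1S,2S)-2-(dimethoxymethyl)-4-methyl-5-oxocyclohex-3-ene-1-carboxylate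
Conditions: Pd(OAc)2 (10 mol %), O2 (1 atm), DMSO, 60 °C
Reagents that add atoms: none
Why: Saegusa–Ito oxidation of the silyl enol ether (oxo-π-allyl palladium, β-hydride elimination into the ring) gives the 2-methylcyclohexenone regiospecifically; the two stereocentres are untouched.

**Step 5**
Reactants: 6 methyl (1S,2S)-2-(dimethoxymethyl)-4-methyl-5-oxocyclohex-3-ene-1-carboxylate
Product: 7 methyl (1S,2S,5R)-2-(dimethoxymethyl)-5-hydroxy-4,5-dimethylcyclohex-3-ene-1-carboxylate
Conditions: MeLi, CeCl3, THF, −78 °C; then H2O
Reagents that add atoms: methyllithium, [Li]C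
Why: Organocerium 1,2-addition to the enone (the ester is inert at −78 °C) occurs by axial attack on the half-chair anti to the pseudo-equatorial CO2Me, so the new methyl is trans and the tertiary OH cis to the ester (5R).

**Step 6**
Reactants: 7 methyl (1S,2S,5R)-2-(dimethoxymethyl)-5-hydroxy-4,5-dimethylcyclohex-3-ene-1-carboxylate
Product: 10 methyl (1S,2S,5R)-1-acetoxy-2-(dimethoxymethyl)-5-hydroxy-4,5-dimethylcyclohex-3-ene-1-carboxylate, via bis-silyl ketene acetal 8 (not isolated), via silyl ether acetate 9 (not isolated)
Conditions: LiN(i-Pr)2 (2.4 equiv), Me3SiCl (3 equiv), THF, −78 °C; Pb(OAc)4, CH2Cl2, −40 → 0 °C; citric acid, MeOH, 0 °C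
Reagents that add atoms: chlorotrimethylsilane (kept only in 8 and 9), C[Si](C)(C)Cl; lead tetraacetate, CC(=O)O[Pb](OC(C)=O)(OC(C)=O)OC(C)=O
Why: Rubottom-type lead tetraacetate oxidation of the silyl ketene acetal gives the α-acetoxy ester directly; the acetoxy group enters equatorially, anti to the neighbouring CH(OMe)2 and to the syn-axial methyl of the carbinol, so OAc ends cis to the tertiary OH and the ester cis to CH(OMe)2 (1S), and methanolysis frees the tertiary alcohol.

**Step 7**
Reactants: 10 methyl (1S,2S,5R)-1-acetoxy-2-(dimethoxymethyl)-5-hydroxy-4,5-dimethylcyclohex-3-ene-1-carboxylate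
Product: 11 methyl (1S,2S,3S,4S,5R)-1-acetoxy-2-(dimethoxymethyl)-3,4-epoxy-5-hydroxy-4,5-dimethylcyclohexane-1-carboxylate
Conditions: VO(acac)2 (5 mol %), t-BuOOH, CH2Cl2, 0 → 25 °C
Reagents that add atoms: tert-butyl hydroperoxide, CC(C)(C)OO
Why: Hydroxyl-directed vanadium-catalysed epoxidation of the allylic tertiary alcohol delivers oxygen syn to the OH (also the face anti to CH(OMe)2), which sets both oxirane carbons.

**Step 8**
Reactants: 11 methyl (1S,2S,3S,4S,5R)-1-acetoxy-2-(dimethoxymethyl)-3,4-epoxy-5-hydroxy-4,5-dimethylcyclohexane-1-carboxylate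
Product: 13 tricyclic tetronate acetal (furan-2(5H)-one fused to a 2-oxabicyclo[2.2.2]octane; CH(OMe)2 syn to the tetronate bridge; both OH groups anti to the ether bridge), via epoxy spirotetronic acid 12 (not isolated)
Conditions: LiN(SiMe3)2 (3.3 equiv), THF, −78 → −30 °C; AcOH; then (+)-10-camphorsulfonic acid (10 mol %), CH2Cl2, 25 °C
Reagents that add atoms: none
Why: Dieckmann condensation of the acetate enolate onto the adjacent ester gives the tetronic acid, whose enol oxygen then opens the epoxide at the tertiary carbon with inversion (acid-catalysed, as in abyssomicin core syntheses), closing the 2-oxabicyclo[2.2.2]octane and leaving the secondary OH anti to the new ether bridge.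

**Step 9**
Reactants: 14 (R)-lactic acid
Product: 15 (2R,5R)-2-tert-butyl-5-methyl-1,3-dioxolan-4-one
Conditions: t-BuCHO, p-toluenesulfonic acid (cat.), pentane, reflux (Dean–Stark); recrystallise the cis isomer
Reagents that add atoms: pivaldehyde, CC(C)(C)C=O
Why: Acetalisation (Seebach dioxolanone) keeps the lactic acid centre and places the tert-butyl group cis to the methyl in the thermodynamic, crystalline isomer.

**Step 10**
Reactants: 15 (2R,5R)-2-tert-butyl-5-methyl-1,3-dioxolan-4-one; 1 3-methylbut-3-en-2-one
Product: 17 (4S,6S)-4-hydroxy-4,6-dimethylcyclohexane-1,3-dione, via Michael adduct 16 (not isolated)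
Conditions: LiN(i-Pr)2, THF, −78 °C; then 1; then KOt-Bu (0.2 equiv), t-BuOH, −78 → 25 °C; 1 M HCl
Reagents that add atoms: none
Why: Self-regeneration of the stereocentre: the dioxolanone enolate adds to the enone (Michael addition) anti to tert-butyl, giving the 4S carbinol carbon; the equilibrated methyl-ketone enolate then closes onto the dioxolanone carbonyl (Claisen cyclisation, pivaldehyde is lost) through the chair with both methyls equatorial (Curtin–Hammett), which sets 6S before the product is frozen as its enolate.

**Step 11**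
Reactants: 13 tricyclic tetronate acetal; 17 (4S,6S)-4-hydroxy-4,6-dimethylcyclohexane-1,3-dione
Product: 20 CNP0073514.1 (target), via tricyclic aldehyde 18 (not isolated), via aldol adduct 19 (not isolated)
Conditions: CF3CO2H–H2O (9:1), CH2Cl2, 0 °C, evaporate; then 17, Mg(OTf)2 (1.5 equiv), Et3N (0.5 equiv), THF–H2O (20:1), 0 → 50 °C
Reagents that add atoms: water, O
Why: Proposed new method: after acetal hydrolysis the soft-enolised dione adds to the aldehyde (aldol), the dione carbon of adduct 19 attacks the tetronate β-carbon 5-exo from the only face the tether allows (cyclopentane and quaternary ether carbon), and the resulting lactone enolate adds to the nearer ring ketone (C-1, flanked by CHMe) to give a cyclobutanolate that fragments by retro-aldol, so the tetronate C=C is inserted into the C1–C2 bond of the dione (six- to eight-membered ring) and the enolised β-keto lactone appears; Mg2+ held by the new alkoxide, the α-ketol and the ether oxygen is expected to place the carbinol oxygen on the cage side and to leave C-1 free to migrate, and protonation gives the cis ring fusion; closest known reactions are the De Mayo reaction (photochemical [2+2] then retro-aldol), anionic Michael–aldol–retro-Dieckmann two-carbon ring expansions, acyl-alkylation insertions into β-dicarbonyl C–C bonds and the abyssomicin C to D transannular Michael addition.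

**Compound list**
1 | 3-methylbut-3-en-2-one | CC(=O)C(C)=C | starting material
2 | 3-methyl-2-[(triisopropylsilyl)oxy]buta-1,3-diene | C=C(C)C(=C)O[Si](C(C)C)(C(C)C)C(C)C | intermediate
3 | methyl (E)-4-oxobut-2-enoate | COC(=O)/C=C/C=O | starting material
4 | methyl (1S,6S)-6-formyl-4-methyl-3-[(triisopropylsilyl)oxy]cyclohex-3-ene-1-carboxylate (CHO and CO2Me trans) | O=C[C@H]1CC(C)=C(O[Si](C(C)C)(C(C)C)C(C)C)C[C@@H]1C(=O)OC | intermediate
5 | methyl (1S,6S)-6-(dimethoxymethyl)-4-methyl-3-[(triisopropylsilyl)oxy]cyclohex-3-ene-1-carboxylate | COC(OC)[C@H]1CC(C)=C(O[Si](C(C)C)(C(C)C)C(C)C)C[C@@H]1C(=O)OC | intermediate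
6 | methyl (1S,2S)-2-(dimethoxymethyl)-4-methyl-5-oxocyclohex-3-ene-1-carboxylate | COC(OC)[C@H]1C=C(C)C(=O)C[C@@H]1C(=O)OC | intermediate
7 | methyl (1S,2S,5R)-2-(dimethoxymethyl)-5-hydroxy-4,5-dimethylcyclohex-3-ene-1-carboxylate (OH cis to CO2Me) | COC(OC)[C@H]1C=C(C)[C@](C)(O)C[C@@H]1C(=O)OC | intermediate
8 | methyl trimethylsilyl ketene acetal of 7 with the tertiary OH as trimethylsilyl ether (ketene acetal geometry not defined) | COC(OC)[C@H]1C=C(C)[C@](C)(O[Si](C)(C)C)CC1=C(OC)O[Si](C)(C)C | intermediate
9 | methyl (1S,2S,5R)-1-acetoxy-2-(dimethoxymethyl)-4,5-dimethyl-5-[(trimethylsilyl)oxy]cyclohex-3-ene-1-carboxylate | COC(OC)[C@H]1C=C(C)[C@](C)(O[Si](C)(C)C)C[C@@]1(OC(C)=O)C(=O)OC | intermediate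
10 | methyl (1S,2S,5R)-1-acetoxy-2-(dimethoxymethyl)-5-hydroxy-4,5-dimethylcyclohex-3-ene-1-carboxylate (OAc cis to OH, trans to CH(OMe)2) | COC(OC)[C@H]1C=C(C)[C@](C)(O)C[C@@]1(OC(C)=O)C(=O)OC | intermediate
11 | methyl (1S,2S,3S,4S,5R)-1-acetoxy-2-(dimethoxymethyl)-3,4-epoxy-5-hydroxy-4,5-dimethylcyclohexane-1-carboxylate (oxirane O cis to OH and OAc) | COC(OC)[C@H]1[C@@H]2O[C@]2(C)[C@](C)(O)C[C@@]1(OC(C)=O)C(=O)OC | intermediate
12 | epoxy spirotetronic acid (4-hydroxyfuran-2(5H)-one spiro-fused at C-5 to the epoxycyclohexane of 11) | COC(OC)[C@H]1[C@@H]2O[C@]2(C)[C@](C)(O)C[C@]13OC(=O)C=C3O | intermediate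
13 | tricyclic tetronate acetal (tetronate fused to a 2-oxabicyclo[2.2.2]octane; CH(OMe)2 syn to the tetronate bridge; secondary and tertiary OH anti to the ether bridge) | COC(OC)[C@H]1[C@H](O)[C@@]2(C)OC3=CC(=O)O[C@@]13C[C@@]2(C)O | intermediate
14 | (R)-lactic acid | C[C@@H](O)C(=O)O | starting material
15 | (2R,5R)-2-tert-butyl-5-methyl-1,3-dioxolan-4-one (cis) | C[C@H]1O[C@@H](C(C)(C)C)OC1=O | intermediate
16 | (2R,5S)-2-tert-butyl-5-methyl-5-(2-methyl-3-oxobutyl)-1,3-dioxolan-4-one (side-chain centre as epimer mixture) | CC(=O)C(C)C[C@]1(C)O[C@@H](C(C)(C)C)OC1=O | intermediate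
17 | (4S,6S)-4-hydroxy-4,6-dimethylcyclohexane-1,3-dione (methyls cis, OH trans to the C-6 methyl) | C[C@H]1C[C@](C)(O)C(=O)CC1=O | intermediate
18 | tricyclic aldehyde (13 with CHO in place of CH(OMe)2) | O=C[C@H]1[C@H](O)[C@@]2(C)OC3=CC(=O)O[C@@]13C[C@@]2(C)O | intermediate
19 | aldol adduct of 17 (C-2) with aldehyde 18, drawn as the enol and as the carbinol epimer that cyclises | C[C@H]1C[C@](C)(O)C(=O)C(=C1O)[C@@H](O)[C@H]2[C@H](O)[C@@]3(C)OC4=CC(=O)O[C@@]24C[C@@]3(C)O | intermediate
20 | CNP0073514.1 | C[C@H]1C[C@](C)(O)C(=O)[C@@H]2[C@@H](O)[C@H]3[C@H](O)[C@@]4(C)O[C@@]25/C(=C\1O)C(=O)O[C@@]35C[C@@]4(C)O | target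

**Step count**
Total steps: 11. Longest linear sequence: 9 (steps 1–8 and 11); steps 9–10 make the dione in parallel.

**Steps most likely to fail**

Step 11 (the new ring expansion). The Michael addition to the tetronate may be too slow, so that the dehydrated alkylidene dione is diverted (for example by hetero-Diels–Alder addition to the tetronate). The other ring carbonyl may migrate, or the wrong carbinol epimer may cyclise. The fallback uses known photochemistry and sets out from 13 and 17. Acetal 13 is hydrolysed to 18 as before and condensed with 17 in water at 25 °C to give 19. Irradiation of 19 (350 nm, MeCN) brings about the intramolecular [2+2] photocycloaddition of the dione enol to the tetronate C=C (De Mayo reaction; five-membered ring closure first), giving the cyclobutanol photoadduct F1. Its retro-aldol opening, spontaneous or with a trace of Et3N, comes back to the route at 20.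

Step 2 (asymmetric Diels–Alder). The level of induction with this doubly activated dienophile is not secured by a close precedent, and the silyl enol ether may react with the activated aldehyde. The facial sense is to be established on the first run. The fallback replaces catalyst control by auxiliary control; it sets out from 3 and 2 and returns at 4. Aldehyde 3 is oxidised (NaClO2, NaH2PO4, 2-methylbut-2-ene) to monomethyl fumarate F2. This is activated with pivaloyl chloride and Et3N as the mixed anhydride F3 and coupled with (S)-4-benzyloxazolidin-2-one (LiCl) to the imide dienophile F4. The Et2AlCl-chelated imide is now the stronger activating group, so the Diels–Alder reaction with 2 (CH2Cl2, −78 °C) has the same regiochemistry and gives the adduct F5 on the face away from the benzyl group. LiBH4 (Et2O, 1 equiv H2O) cleaves the imide selectively to the primary alcohol F6, and Dess–Martin oxidation gives 4.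

Step 8 (Dieckmann closure and ether-bridge formation). The tertiary alkoxide may take the acetyl group from the neighbouring oxygen before the Dieckmann closure, the epoxide may suffer under the base, and the neighbouring carbinol may erode the preference for opening at the tertiary carbon. The fallback follows the order used in Sorensen's abyssomicin C endgame and sets out from 9, which is isolated by leaving out the methanolysis in step 6. With LiN(SiMe3)2 and an acidic work-up, 9 gives the spirotetronic acid F7 with no free alkoxide present during the condensation. O-Methylation (Me2SO4, K2CO3, acetone) gives the methyl tetronate F8, and hydroxyl-directed epoxidation (VO(acac)2, t-BuOOH) gives the stable epoxide F9. LiCl in DMSO at 50 °C removes the methyl group to give 12, and p-toluenesulfonic acid closes the ether bridge, so the route is rejoined at 13.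

Further compounds
F1 | step 11 | cyclobutanol photoadduct of 19 (cyclobutane from the dione enol C=C and the tetronate C=C; tertiary cyclobutanol) | C[C@H]1C[C@](C)(O)C(=O)[C@]23[C@@H](O)[C@H]4[C@H](O)[C@@]5(C)O[C@@]36[C@@H]([C@@]12O)C(=O)O[C@@]46C[C@@]5(C)O
F2 | step 2 | monomethyl fumarate | COC(=O)/C=C/C(=O)O
F3 | step 2 | pivaloyl mixed anhydride of monomethyl fumarate | COC(=O)/C=C/C(=O)OC(=O)C(C)(C)C
F4 | step 2 | methyl (E)-4-[(4S)-4-benzyl-2-oxo-1,3-oxazolidin-3-yl]-4-oxobut-2-enoate | COC(=O)/C=C/C(=O)N1C(=O)OC[C@@H]1Cc1ccccc1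
F5 | step 2 | Diels–Alder adduct of F4 and 2 (imide analogue of 4; same ring configuration) | O=C([C@H]1CC(C)=C(O[Si](C(C)C)(C(C)C)C(C)C)C[C@@H]1C(=O)OC)N2C(=O)OC[C@@H]2Cc3ccccc3
F6 | step 2 | methyl (1S,6S)-6-(hydroxymethyl)-4-methyl-3-[(triisopropylsilyl)oxy]cyclohex-3-ene-1-carboxylate | OC[C@H]1CC(C)=C(O[Si](C(C)C)(C(C)C)C(C)C)C[C@@H]1C(=O)OC
F7 | step 8 | spirotetronic acid of the cyclohexene (12 without the epoxide) | COC(OC)[C@H]1C=C(C)[C@](C)(O)C[C@]12OC(=O)C=C2O
F8 | step 8 | methyl tetronate of F7 | COC(OC)[C@H]1C=C(C)[C@](C)(O)C[C@]12OC(=O)C=C2OC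
F9 | step 8 | epoxide of F8 (oxirane O cis to the tertiary OH) | COC(OC)[C@H]1[C@@H]2O[C@]2(C)[C@](C)(O)C[C@]13OC(=O)C=C3OC
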